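## Structural features

The target is a 5,6,7,8-tetrahydro-1H-isochromen-8-one. Ring A (C4a, C5, C6, C7, C8, C8a) is a cyclohexenone fused through the C4a=C8a double bond to a 2H-pyran (ring B: C1, O2, C3, C4) that carries an (E)-prop-1-enyl group on C3. The chain O2–C3=C4–C4a=C8a–C8=O is a doubly vinylogous ester. This makes the C8 ketone a poor electrophile, the C5 hydrogens acidic and the dienyl ether sensitive to strong acid. Ring A has two adjacent stereocentres: C6 (R, secondary hydroxyl) and the quaternary C7 (S, methyl and acyloxy, alpha to the ketone), with O6 and O7 trans. O7 is acylated by 4-hydroxy-2-methoxy-6-methylbenzoic acid, whose carboxyl carbon lies between C–OCH3 and C–CH3. Fragile points are the alpha-oxygenated ketone (acyloin shift under base), a possible acyl shift from O7 to O6, loss of O6 by elimination after C5 deprotonation, and the free phenol. The real difficulty is the ester, which joins a tertiary alkoxide to a doubly flanked acyl carbon; the second is a trans diol with a quaternary centre on a ring that also needs the C4a/C8a unsaturation. The key step uses the three contiguous arene carbons C(OCH3)–C(C=O)–C(CH3): this is the pattern left when an aryne next to OCH3 takes a carbon nucleophile on the far carbon and an electrophile on the near one.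

## Logic of the disconnections

29 to 28: the two O–Si bonds (O6 and the phenol oxygen) are cut last. Both hydroxyls would quench an organomagnesium reagent, so they stay masked through the ester formation. The forward step must remove two silyl groups without opening the dienyl ether or moving the acyl group to O6.

28 to 19, 23 and 24: the aryl–carbonyl and aryl–CH3 bonds are cut. The ester is then made by a carbon nucleophile attacking a carbonate-type carbonyl already bound to O7, not by the tertiary alkoxide attacking a 2,6-disubstituted acyl group. The molecule falls into the bicyclic core, a six-carbon arene and a one-carbon unit. The forward step needs regiocontrol in the addition to the aryne, an aryl anion that prefers the O7 carbonyl over C8, and no free 24 when 19 is added.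

19 to 17 and 18: the O7–C(=O) bond is cut. The forward step is O-acylation of a tertiary alpha-ketol anion and must be run cold to avoid an acyloin shift.

23 to 22, 21 and 20: the O–S, C–I and O–Si bonds are removed in turn. The bulky silyl ether blocks two of the three free ring positions, so iodine should enter between OH and OCH3.

17 to 15 through 16: the O2–C3 bond is cut. Ring B becomes a primary alcohol on C8a and an alkyne on C4a. The forward step needs 6-endo closure and selective removal of a primary silyl ether.

15 to 10 and 12 (12 from 11): the C4a–C4 bond is cut between an sp2 and an sp carbon. The five-carbon side chain arrives in one piece with its E double bond. The forward step needs the leaving group on C4a, not on C8.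

10 to 9 to 6: the C4a–O bond of the enol sulfonate goes back to a 1,3-dione, and the C4a carbonyl goes back to the isopropenyl-bearing carbon of 6. That stereocentre has done its work by then and is the latent carbonyl. The forward steps need a clean excision of the three-carbon group and sulfonylation of the less hindered enolate oxygen.

6 to 5 to 4: the C8a–C1 bond is cut as an aldol bond. Only one side of the ketone can enolise, because C7 is quaternary.

4 to 3 to 2 to 1: the O6–Si bond, then the C6–O bond (anti opening of an epoxide), then the epoxide itself. The single stereocentre of 1 directs the epoxidation, and anti opening gives the trans diol. Ring A is therefore taken from the chiral pool and not closed at all.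

## Other disconnections considered

Alternative 1: the cut is the C8–C8a bond of ring A. In the forward step the keto ester A1 is treated with LiN(i-Pr)2; the methyl enolate attacks the ester and gives the dione A2 by a 6-exo-trig Claisen closure.
- In favour: both stereocentres come earlier from a catalyst-controlled syn dihydroxylation of an E trisubstituted enoate, which maps directly onto the trans O6/O7 pattern. The starting materials are achiral and cheap.
- Against: enolisation at the C5 methylene would expel the C6 silyloxy group; the ester carbonyl is next to a quaternary silyloxy carbon; A2 still lacks C1 and the hindered benzoate.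
- Comparison: A2 has the same ring A as 9 without the C1 unit. On stereocontrol this alternative is the better one, since reagent control replaces the acid opening of a keto epoxide. On step count to the dione stage the two are about equal. It does not address the ester, so it would still need a step like step 15.

Alternative 2: the cut is the C4a–C8a bond. In the forward step the exocyclic enol ether A3 is hydrated with catalytic Hg(OCOCF3)2 (divalent mercury); the ring opens and the alpha-mercurio ketone carbon adds to the aldehyde to give the hydroxy ketone A4 (Ferrier carbocyclisation, 6-exo-trig aldol).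
- In favour: the conditions are nearly neutral, and oxygen is already on C4a, so no three-carbon group is thrown away. On atom economy at C4a it is better than the chosen plan.
- Against: mercury, even in catalytic amount, is less safe. A3 is a branched 2-deoxy sugar that must be built in many protecting-group steps, with its own stereochemical problem at the tertiary centre. A4 still needs oxidation, C1 and the ester.
- Comparison: both plans use a sacrificial stereocentre from the chiral pool and are equal in concept. The chosen plan reaches ring A in fewer steps and without a heavy metal.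

Alternative 3: the cut is the C7–C8 bond. In the forward step a chiral triazolylidene carbene converts the aldehyde of A5 into a Breslow intermediate, which adds to the methyl ketone and gives A6, the same compound as 17.
- In favour: ring A and the free tertiary hydroxyl are formed in one catalytic, metal-free step, and the route is convergent. If A5 were easy to make, this would be the shorter way to 17, and on that point it is the better plan.
- Against: the C7 configuration is created in the ring closure and depends on C6 and the catalyst cooperating. The aldehyde is a vinylogous formate and reluctant to form the Breslow intermediate. The base may epimerise C6 next to the ketone. A5 is not simple to make.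
- Comparison: the chosen plan fixes the C6/C7 relation by a stereospecific anti epoxide opening. Downstream of A6 the two plans are identical, so they are equal there and the benzoin is compatible with step 15.

Key step: step 15

Remark: the structures of 19, 23, 28 and 29 were checked atom by atom and agree with each other; (6R,7S) corresponds to O6 and O7 trans, and no correction is needed.
Remark: the ring carbon bearing CH2O in 5 to 8 becomes sp2 in 10; its trans isomer is drawn, and the epimer would serve equally.

Step 1
Reactants: 1 (S)-(+)-carvone, (5S)-2-methyl-5-(prop-1-en-2-yl)cyclohex-2-en-1-one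
Product: 2 (1S,4S,6S)-1-methyl-4-(prop-1-en-2-yl)-7-oxabicyclo[4.1.0]heptan-2-one
Conditions: H2O2 (30% aq.), NaOH (cat.), MeOH, 0 °C
Reagents that add atoms: hydrogen peroxide, OO
Why: Weitz–Scheffer nucleophilic epoxidation of the enone; hydroperoxide adds to the beta carbon anti to the isopropenyl group and the enolate closes on the same face, so the epoxide should form trans to the isopropenyl group and fix the later C7 as S; the isolated alkene is inert.

Step 2
Reactants: 2 (1S,4S,6S)-1-methyl-4-(prop-1-en-2-yl)-7-oxabicyclo[4.1.0]heptan-2-one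
Product: 3 (2S,3R,5S)-2,3-dihydroxy-2-methyl-5-(prop-1-en-2-yl)cyclohexan-1-one
Conditions: H2SO4 (0.5 M aq.), THF, 0 °C→rt
Reagents that add atoms: water, O
Why: acid-catalysed epoxide hydrolysis; water should attack the secondary beta carbon from the face opposite the epoxide oxygen, because the tertiary carbon is hindered and deactivated by the carbonyl; inversion there gives the trans diol with 3R, and the tertiary centre is untouched.

Step 3
Reactants: 3 (2S,3R,5S)-2,3-dihydroxy-2-methyl-5-(prop-1-en-2-yl)cyclohexan-1-one
Product: 4 (2S,3R,5S)-3-(tert-butyldimethylsilyloxy)-2-hydroxy-2-methyl-5-(prop-1-en-2-yl)cyclohexan-1-one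
Conditions: TBSOTf (1.05 equiv), 2,6-lutidine, CH2Cl2, −78→−40 °C
Reagents that add atoms: tert-butyldimethylsilyl trifluoromethanesulfonate, CC(C)(C)[Si](C)(C)OS(=O)(=O)C(F)(F)F
Why: chemoselective silyl ether formation; the secondary hydroxyl should react well before the tertiary alpha-ketol hydroxyl at low temperature.

Step 4
Reactants: 4 (2S,3R,5S)-3-(tert-butyldimethylsilyloxy)-2-hydroxy-2-methyl-5-(prop-1-en-2-yl)cyclohexan-1-one
Product: 5 (2S,3R,5S,6S)-3-(tert-butyldimethylsilyloxy)-2-hydroxy-6-(hydroxymethyl)-2-methyl-5-(prop-1-en-2-yl)cyclohexan-1-one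
Conditions: LiN(i-Pr)2 (2.1 equiv), THF, −78 °C; CH2O (gas, from paraformaldehyde), −78 °C; NH4Cl
Reagents that add atoms: formaldehyde, C=O
Why: aldol addition of a ketone lithium enolate to formaldehyde; the first equivalent of base removes the hydroxyl proton and the second can enolise only toward C6, because C2 is quaternary; the electrophile should enter anti to the neighbouring isopropenyl group, and the new centre is lost later.

Step 5
Reactants: 5 (2S,3R,5S,6S)-3-(tert-butyldimethylsilyloxy)-2-hydroxy-6-(hydroxymethyl)-2-methyl-5-(prop-1-en-2-yl)cyclohexan-1-one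
Product: 6 (2S,3R,5S,6S)-3-(tert-butyldimethylsilyloxy)-6-{[(tert-butyldimethylsilyl)oxy]methyl}-2-hydroxy-2-methyl-5-(prop-1-en-2-yl)cyclohexan-1-one
Conditions: TBSCl, imidazole, DMF, 0 °C
Reagents that add atoms: tert-butyldimethylsilyl chloride, CC(C)(C)[Si](C)(C)Cl
Why: selective silylation of the primary hydroxyl; it protects the beta-hydroxy ketone against retro-aldol cleavage and dehydration, and the tertiary hydroxyl should not react.

Step 6
Reactants: 6 (2S,3R,5S,6S)-3-(tert-butyldimethylsilyloxy)-6-{[(tert-butyldimethylsilyl)oxy]methyl}-2-hydroxy-2-methyl-5-(prop-1-en-2-yl)cyclohexan-1-one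
Product: 9 (4S,5R)-5-(tert-butyldimethylsilyloxy)-2-{[(tert-butyldimethylsilyl)oxy]methyl}-4-hydroxy-4-methylcyclohexane-1,3-dione, via methoxy hydroperoxide 7 (not isolated), via TEMPO ether 8 (not isolated)
Conditions: O3, MeOH–CH2Cl2, −78 °C; FeSO4·7H2O, TEMPO, −78 °C→rt; Mg(O2CC6H4CO3H)2·6H2O, NaHCO3, 0 °C→rt
Reagents that add atoms: TEMPO (2,2,6,6-tetramethylpiperidin-1-oxyl), CC1(C)CCCC(C)(C)N1[O]
Why: oxodealkenylation; ozonolysis in methanol gives the alpha-methoxy hydroperoxide, divalent iron cleaves the O–O bond, the alkoxy radical fragments to methyl acetate and a ring radical that TEMPO traps, and peracid oxidation of the alkoxyamine gives the ketone; the two carbinol centres are not involved.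

Step 7
Reactants: 9 (4S,5R)-5-(tert-butyldimethylsilyloxy)-2-{[(tert-butyldimethylsilyl)oxy]methyl}-4-hydroxy-4-methylcyclohexane-1,3-dione
Product: 10 (4S,5R)-5-(tert-butyldimethylsilyloxy)-2-{[(tert-butyldimethylsilyl)oxy]methyl}-4-hydroxy-4-methyl-3-oxocyclohex-1-en-1-yl trifluoromethanesulfonate
Conditions: PhNTf2, Et3N, CH2Cl2, 0 °C→rt
Reagents that add atoms: N-phenylbis(trifluoromethanesulfonimide), O=S(=O)(N(c1ccccc1)S(=O)(=O)C(F)(F)F)C(F)(F)F
Why: enol triflate formation from a 1,3-dione enolate; the oxygen on the carbonyl beside the quaternary carbon is shielded and hydrogen-bonded to the tertiary hydroxyl, so the bulky reagent should sulfonylate the remote oxygen; the amine base does not deprotonate the tertiary alcohol.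

Step 8
Reactants: 11 (E)-but-2-enal
Product: 12 (3E)-1,1-dibromopenta-1,3-diene
Conditions: CBr4, PPh3, CH2Cl2, 0 °C
Reagents that add atoms: carbon tetrabromide, BrC(Br)(Br)Br
Why: first stage of the Corey–Fuchs reaction (Wittig-type dibromoolefination of the aldehyde); the E double bond is not touched.

Step 9
Reactants: 10 (4S,5R)-5-(tert-butyldimethylsilyloxy)-2-{[(tert-butyldimethylsilyl)oxy]methyl}-4-hydroxy-4-methyl-3-oxocyclohex-1-en-1-yl trifluoromethanesulfonate; 12 (3E)-1,1-dibromopenta-1,3-diene (2.5 equiv)
Product: 15 (5R,6S)-5-(tert-butyldimethylsilyloxy)-2-{[(tert-butyldimethylsilyl)oxy]methyl}-6-hydroxy-6-methyl-3-[(3E)-pent-3-en-1-yn-1-yl]cyclohex-2-en-1-one, via lithium pentenynide 13 (not isolated), via pentenynylzinc chloride 14 (not isolated)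
Conditions: 12, n-BuLi (2 equiv per 12), THF, −78→0 °C; ZnCl2, 0 °C; 10, Pd(PPh3)4 (5 mol%), THF, rt
Reagents that add atoms: none
Why: second stage of the Corey–Fuchs reaction (bromine–lithium exchange, 1,2-shift, deprotonation) gives the acetylide without isolating the volatile enyne; transmetalation to zinc and Negishi coupling with the enol triflate under zerovalent palladium should form the C–C bond, the excess zinc reagent covering the free hydroxyl.

Step 10
Reactants: 15 (5R,6S)-5-(tert-butyldimethylsilyloxy)-2-{[(tert-butyldimethylsilyl)oxy]methyl}-6-hydroxy-6-methyl-3-[(3E)-pent-3-en-1-yn-1-yl]cyclohex-2-en-1-one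
Product: 17 (6R,7S)-6-(tert-butyldimethylsilyloxy)-7-hydroxy-7-methyl-3-[(E)-prop-1-enyl]-6,7-dihydro-1H-isochromen-8(5H)-one, via hydroxymethyl enynone 16 (not isolated)
Conditions: HF·pyridine, pyridine, THF, 0 °C; aqueous NaHCO3 work-up; Ph3PAuNTf2 (3 mol%), CH2Cl2, rt
Reagents that add atoms: none
Why: the primary silyl ether should cleave well before the secondary one beside the quaternary carbon; monovalent gold then catalyses a 6-endo-dig hydroalkoxylation (cycloisomerisation), the oxygen attacking the alkyne carbon remote from the ring, which is the delta carbon of the dienynone and is stabilised by the propenyl group; protodeauration gives the 2H-pyran.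

Step 11
Reactants: 17 (6R,7S)-6-(tert-butyldimethylsilyloxy)-7-hydroxy-7-methyl-3-[(E)-prop-1-enyl]-6,7-dihydro-1H-isochromen-8(5H)-one; 18 1,1'-carbonyldiimidazole
Product: 19 (6R,7S)-6-(tert-butyldimethylsilyloxy)-7-methyl-8-oxo-3-[(E)-prop-1-enyl]-5,6,7,8-tetrahydro-1H-isochromen-7-yl imidazole-1-carboxylate
Conditions: KN(SiMe3)2 (1.05 equiv), THF, −78 °C; 18 (1.5 equiv), −78→0 °C; NH4Cl
Reagents that add atoms: none
Why: acylation of the tertiary alkoxide by the carbonyl diazolide with loss of one imidazolide; a soluble, titrated amide base at −78 °C replaces a metal hydride, to keep the alpha-ketol anion from rearranging and to leave the C5 hydrogens alone.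

Step 12
Reactants: 20 5-methoxyresorcinol
Product: 21 3-methoxy-5-(triisopropylsilyloxy)phenol
Conditions: TIPSCl (1.0 equiv), imidazole, DMF, 0 °C
Reagents that add atoms: triisopropylsilyl chloride, CC(C)[Si](Cl)(C(C)C)C(C)C
Why: monosilylation of a symmetric diphenol; the outcome is statistical, so unreacted 20 and the bis-silyl ether are to be separated and recycled.

Step 13
Reactants: 21 3-methoxy-5-(triisopropylsilyloxy)phenol
Product: 22 2-iodo-3-methoxy-5-(triisopropylsilyloxy)phenol
Conditions: I2 (1.0 equiv), NaHCO3, THF–H2O, 0 °C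
Reagents that add atoms: iodine, II
Why: electrophilic aromatic iodination of the phenoxide; all three free positions are activated, but two are flanked by the triisopropylsilyloxy group, so iodine should enter between OH and OCH3.

Step 14
Reactants: 22 2-iodo-3-methoxy-5-(triisopropylsilyloxy)phenol
Product: 23 2-iodo-3-methoxy-5-(triisopropylsilyloxy)phenyl 4-chlorobenzenesulfonate
Conditions: 4-ClC6H4SO2Cl, Et3N, DMAP (cat.), CH2Cl2, 0 °C→rt
Reagents that add atoms: 4-chlorobenzenesulfonyl chloride, O=S(=O)(Cl)c1ccc(Cl)cc1
Why: O-sulfonylation of the phenol; the aryl sulfonate is the leaving group for the later aryne formation and survives iodine–magnesium exchange at −78 °C.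

Step 15
Reactants: 19 (6R,7S)-6-(tert-butyldimethylsilyloxy)-7-methyl-8-oxo-3-[(E)-prop-1-enyl]-5,6,7,8-tetrahydro-1H-isochromen-7-yl imidazole-1-carboxylate; 23 2-iodo-3-methoxy-5-(triisopropylsilyloxy)phenyl 4-chlorobenzenesulfonate; 24 methylmagnesium chloride
Product: 28 (6R,7S)-6-(tert-butyldimethylsilyloxy)-7-methyl-8-oxo-3-[(E)-prop-1-enyl]-5,6,7,8-tetrahydro-1H-isochromen-7-yl 2-methoxy-6-methyl-4-(triisopropylsilyloxy)benzoate, via magnesiated aryl sulfonate 25 (not isolated), via aryne 26 (not isolated), via aryl Grignard reagent 27 (not isolated)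
Conditions: 23 (1.5 equiv), i-PrMgCl (1.5 equiv), THF, −78 °C; 24 (1.35 equiv), −78 °C→rt; 19 (1.0 equiv), THF, −40→0 °C; NH4Cl
Reagents that add atoms: none
Why: Proposed new method: iodine–magnesium exchange gives 25, which loses the sulfonate on warming to form aryne 26; 24 adds across it to give 27, and 27 then displaces imidazolide from the O7 carbonyl of 19, so the aryl–CH3 and aryl–carbonyl bonds form in one flask. The closest known reaction type is aryne generation from a 2-iodoaryl sulfonate by iodine–magnesium exchange, addition of a magnesium nucleophile and trapping of the ortho-magnesiated arene with an electrophile; acylation of Grignard reagents by N-acyl azoles is the model for the last event. No ring is closed and no stereocentre is formed; C6 and C7 are not touched. Regioselectivity is needed in the addition to 26: the inductive pull of OCH3 polarises the aryne so that the nucleophile enters at the distal carbon and magnesium ends up beside OCH3, which places the carbonyl between OCH3 and CH3. Chemoselectivity is needed at 19: the C8 ketone is a doubly vinylogous ester next to a quaternary carbon and should be far less electrophilic than the azolide carbonyl. The two ortho groups of 27 should stop a second addition to the new ester. Reagent 24 is made the limiting component relative to 23, so none is left to turn 19 into an acetate; surplus aryne is consumed by aryl–aryne coupling. The ester is thus formed by C–C bond formation at an accessible carbonyl, which avoids attack of a tertiary alkoxide on a 2,6-disubstituted acyl group.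

Step 16
Reactants: 28 (6R,7S)-6-(tert-butyldimethylsilyloxy)-7-methyl-8-oxo-3-[(E)-prop-1-enyl]-5,6,7,8-tetrahydro-1H-isochromen-7-yl 2-methoxy-6-methyl-4-(triisopropylsilyloxy)benzoate
Product: 29 (6R,7S)-6-hydroxy-7-methyl-8-oxo-3-[(E)-prop-1-enyl]-5,6,7,8-tetrahydro-1H-isochromen-7-yl 4-hydroxy-2-methoxy-6-methylbenzoate (target)
Conditions: HF·pyridine, pyridine, THF, 0 °C→rt
Reagents that add atoms: none
Why: fluoride-mediated cleavage of the aryl and the secondary silyl ether; the weakly acidic medium and the hindered acyl group should suppress acyl migration to O6 and deprotonation at C5.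

Compound list

1 | (S)-(+)-carvone, (5S)-2-methyl-5-(prop-1-en-2-yl)cyclohex-2-en-1-one | C=C(C)[C@@H]1CC(=O)C(C)=CC1 | starting material
2 | (1S,4S,6S)-1-methyl-4-(prop-1-en-2-yl)-7-oxabicyclo[4.1.0]heptan-2-one | C=C(C)[C@@H]1CC(=O)[C@@]2(C)O[C@H]2C1 | intermediate
3 | (2S,3R,5S)-2,3-dihydroxy-2-methyl-5-(prop-1-en-2-yl)cyclohexan-1-one | C=C(C)[C@@H]1CC(=O)[C@@](C)(O)[C@H](O)C1 | intermediate
4 | (2S,3R,5S)-3-(tert-butyldimethylsilyloxy)-2-hydroxy-2-methyl-5-(prop-1-en-2-yl)cyclohexan-1-one | C=C(C)[C@@H]1CC(=O)[C@@](C)(O)[C@H](O[Si](C)(C)C(C)(C)C)C1 | intermediate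
5 | (2S,3R,5S,6S)-3-(tert-butyldimethylsilyloxy)-2-hydroxy-6-(hydroxymethyl)-2-methyl-5-(prop-1-en-2-yl)cyclohexan-1-one | C=C(C)[C@@H]1[C@@H](CO)C(=O)[C@@](C)(O)[C@H](O[Si](C)(C)C(C)(C)C)C1 | intermediate
6 | (2S,3R,5S,6S)-3-(tert-butyldimethylsilyloxy)-6-{[(tert-butyldimethylsilyl)oxy]methyl}-2-hydroxy-2-methyl-5-(prop-1-en-2-yl)cyclohexan-1-one | C=C(C)[C@@H]1[C@@H](CO[Si](C)(C)C(C)(C)C)C(=O)[C@@](C)(O)[C@H](O[Si](C)(C)C(C)(C)C)C1 | intermediate
7 | methoxy hydroperoxide: 6 with the isopropenyl group replaced by 1-hydroperoxy-1-methoxyethyl (mixture at the new carbon) | COC(C)(OO)[C@@H]1[C@@H](CO[Si](C)(C)C(C)(C)C)C(=O)[C@@](C)(O)[C@H](O[Si](C)(C)C(C)(C)C)C1 | intermediate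
8 | TEMPO ether: 6 with the isopropenyl group replaced by (2,2,6,6-tetramethylpiperidin-1-yl)oxy (mixture at that carbon) | CC1(C)CCCC(C)(C)N1OC1[C@@H](CO[Si](C)(C)C(C)(C)C)C(=O)[C@@](C)(O)[C@H](O[Si](C)(C)C(C)(C)C)C1 | intermediate
9 | (4S,5R)-5-(tert-butyldimethylsilyloxy)-2-{[(tert-butyldimethylsilyl)oxy]methyl}-4-hydroxy-4-methylcyclohexane-1,3-dione (enolised; C2 not a defined centre) | O=C1C(CO[Si](C)(C)C(C)(C)C)C(=O)[C@@](C)(O)[C@H](O[Si](C)(C)C(C)(C)C)C1 | intermediate
10 | (4S,5R)-5-(tert-butyldimethylsilyloxy)-2-{[(tert-butyldimethylsilyl)oxy]methyl}-4-hydroxy-4-methyl-3-oxocyclohex-1-en-1-yl trifluoromethanesulfonate | FC(F)(F)S(=O)(=O)OC1=C(CO[Si](C)(C)C(C)(C)C)C(=O)[C@@](C)(O)[C@H](O[Si](C)(C)C(C)(C)C)C1 | intermediate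
11 | (E)-but-2-enal | C/C=C/C=O | starting material
12 | (3E)-1,1-dibromopenta-1,3-diene | C/C=C/C=C(Br)Br | intermediate
13 | lithium (3E)-pent-3-en-1-yn-1-ide | C/C=C/C#C[Li] | intermediate
14 | chloro[(3E)-pent-3-en-1-yn-1-yl]zinc | C/C=C/C#C[Zn]Cl | intermediate
15 | (5R,6S)-5-(tert-butyldimethylsilyloxy)-2-{[(tert-butyldimethylsilyl)oxy]methyl}-6-hydroxy-6-methyl-3-[(3E)-pent-3-en-1-yn-1-yl]cyclohex-2-en-1-one | C/C=C/C#CC1=C(CO[Si](C)(C)C(C)(C)C)C(=O)[C@@](C)(O)[C@H](O[Si](C)(C)C(C)(C)C)C1 | intermediate
16 | (5R,6S)-5-(tert-butyldimethylsilyloxy)-6-hydroxy-2-(hydroxymethyl)-6-methyl-3-[(3E)-pent-3-en-1-yn-1-yl]cyclohex-2-en-1-one | C/C=C/C#CC1=C(CO)C(=O)[C@@](C)(O)[C@H](O[Si](C)(C)C(C)(C)C)C1 | intermediate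
17 | (6R,7S)-6-(tert-butyldimethylsilyloxy)-7-hydroxy-7-methyl-3-[(E)-prop-1-enyl]-6,7-dihydro-1H-isochromen-8(5H)-one | C/C=C/C1=CC2=C(CO1)C(=O)[C@@](C)(O)[C@H](O[Si](C)(C)C(C)(C)C)C2 | intermediate
18 | 1,1'-carbonyldiimidazole | O=C(n1ccnc1)n1ccnc1 | starting material
19 | (6R,7S)-6-(tert-butyldimethylsilyloxy)-7-methyl-8-oxo-3-[(E)-prop-1-enyl]-5,6,7,8-tetrahydro-1H-isochromen-7-yl imidazole-1-carboxylate | C/C=C/C1=CC2=C(CO1)C(=O)[C@@](C)(OC(=O)n1ccnc1)[C@H](O[Si](C)(C)C(C)(C)C)C2 | intermediate
20 | 5-methoxyresorcinol | COc1cc(O)cc(O)c1 | starting material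
21 | 3-methoxy-5-(triisopropylsilyloxy)phenol | COc1cc(O)cc(O[Si](C(C)C)(C(C)C)C(C)C)c1 | intermediate
22 | 2-iodo-3-methoxy-5-(triisopropylsilyloxy)phenol | COc1cc(O[Si](C(C)C)(C(C)C)C(C)C)cc(O)c1I | intermediate
23 | 2-iodo-3-methoxy-5-(triisopropylsilyloxy)phenyl 4-chlorobenzenesulfonate | COc1cc(O[Si](C(C)C)(C(C)C)C(C)C)cc(OS(=O)(=O)c2ccc(Cl)cc2)c1I | intermediate
24 | methylmagnesium chloride | C[Mg]Cl | starting material
25 | {2-[(4-chlorophenyl)sulfonyloxy]-6-methoxy-4-(triisopropylsilyloxy)phenyl}magnesium chloride | COc1cc(O[Si](C(C)C)(C(C)C)C(C)C)cc(OS(=O)(=O)c2ccc(Cl)cc2)c1[Mg]Cl | intermediate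
26 | 3-methoxy-5-(triisopropylsilyloxy)benzyne (1,2-didehydrobenzene) | COC1=CC(O[Si](C(C)C)(C(C)C)C(C)C)=CC#C1 | intermediate
27 | [2-methoxy-6-methyl-4-(triisopropylsilyloxy)phenyl]magnesium chloride | COc1cc(O[Si](C(C)C)(C(C)C)C(C)C)cc(C)c1[Mg]Cl | intermediate
28 | (6R,7S)-6-(tert-butyldimethylsilyloxy)-7-methyl-8-oxo-3-[(E)-prop-1-enyl]-5,6,7,8-tetrahydro-1H-isochromen-7-yl 2-methoxy-6-methyl-4-(triisopropylsilyloxy)benzoate | C/C=C/C1=CC2=C(CO1)C(=O)[C@@](C)(OC(=O)c1c(C)cc(O[Si](C(C)C)(C(C)C)C(C)C)cc1OC)[C@H](O[Si](C)(C)C(C)(C)C)C2 | intermediate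
29 | (6R,7S)-6-hydroxy-7-methyl-8-oxo-3-[(E)-prop-1-enyl]-5,6,7,8-tetrahydro-1H-isochromen-7-yl 4-hydroxy-2-methoxy-6-methylbenzoate | C/C=C/C1=CC2=C(CO1)C(=O)[C@@](C)(OC(=O)c1c(C)cc(O)cc1OC)[C@H](O)C2 | target

Total step count: 16. Longest linear sequence: 12 steps (steps 1 to 7, 9, 10, 11, 15 and 16, from 1 to 29).

Least certain steps

Step 15 (key step). Several processes may interfere:
- acyl transfer may fail because the di-ortho-substituted aryl Grignard reagent is slow to add to the carbonyl on a tertiary oxygen;
- the tetrahedral intermediate may expel the tertiary alkoxide in place of imidazolide;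
- the Grignard reagent may deprotonate C5;
- the aryne may be consumed by aryl–aryne coupling before methyl addition is complete.

Fallback with known chemistry, setting out from 23 and 17 and returning at 28: 27 is generated from 23 as in step 15 and quenched with CO2 to give 2-methoxy-6-methyl-4-(triisopropylsilyloxy)benzoic acid F1. This is converted with 1-chloro-N,N,2-trimethylprop-1-en-1-amine into 2-methoxy-6-methyl-4-(triisopropylsilyloxy)benzoyl chloride F2. The potassium alkoxide of 17 (KN(SiMe3)2, THF, −78 °C) is then acylated with F2 to give 28. This acylation is a known reaction type but should be slow for steric reasons.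

Step 2. Acid may hydrate the isopropenyl group or let a hydroxyl add to it, and the deactivated keto epoxide may open slowly. Fallback from 2 back to 3: nucleophilic opening with benzoic acid and catalytic tetrabutylammonium benzoate in toluene at 80 °C (substitution with inversion at the secondary carbon, no strong acid) gives (1R,2S,5S)-2-hydroxy-2-methyl-3-oxo-5-(prop-1-en-2-yl)cyclohexyl benzoate F3. Methanolysis with K2CO3 in MeOH at 0 °C then returns 3.

Step 6. The peracid may over-oxidise the enol of the new dione or insert oxygen beside the C8 ketone, and acidic methanol may remove the primary silyl ether. Fallback from 6 back to 9 by a Criegee rearrangement sequence: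
- ozonolysis in MeOH, then Ac2O, Et3N and DMAP, gives (1S,2R,4S,5R)-5-(tert-butyldimethylsilyloxy)-2-{[(tert-butyldimethylsilyl)oxy]methyl}-4-hydroxy-4-methyl-3-oxocyclohexyl acetate F4;
- brief methanolysis with K2CO3 in MeOH at 0 °C gives (2S,3R,5S,6R)-3-(tert-butyldimethylsilyloxy)-6-{[(tert-butyldimethylsilyl)oxy]methyl}-2,5-dihydroxy-2-methylcyclohexan-1-one F5;
- Dess–Martin oxidation gives 9.

Step 7. Sulfonylation may occur at the wrong enolate oxygen (on C8) or at O7. Fallback from 9, returning at 16 and then 17 as in step 10: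
- O7 is silylated first (TESOTf, 2,6-lutidine; the enol silyl ether is lost on work-up) to give (4S,5R)-5-(tert-butyldimethylsilyloxy)-2-{[(tert-butyldimethylsilyl)oxy]methyl}-4-methyl-4-(triethylsilyloxy)cyclohexane-1,3-dione F6, whose C8 oxygen is more strongly shielded;
- triflation as in step 7 gives (4S,5R)-5-(tert-butyldimethylsilyloxy)-2-{[(tert-butyldimethylsilyl)oxy]methyl}-4-methyl-3-oxo-4-(triethylsilyloxy)cyclohex-1-en-1-yl trifluoromethanesulfonate F7;
- coupling as in step 9 gives (5R,6S)-5-(tert-butyldimethylsilyloxy)-2-{[(tert-butyldimethylsilyl)oxy]methyl}-6-methyl-3-[(3E)-pent-3-en-1-yn-1-yl]-6-(triethylsilyloxy)cyclohex-2-en-1-one F8;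
- HF·pyridine removes the primary silyl and the triethylsilyl group to give 16.

Step 10. Ring closure may take the 5-exo course, or the secondary silyl ether may be lost during the selective desilylation. Fallback from 16 (isolated after the desilylation) to 17: piperidine adds to the dienynone at the carbon remote from the ring to give (5R,6S)-5-(tert-butyldimethylsilyloxy)-6-hydroxy-2-(hydroxymethyl)-6-methyl-3-[(3E)-2-(piperidin-1-yl)penta-1,3-dien-1-yl]cyclohex-2-en-1-one F9, in which the position of the heteroatom is fixed by conjugate addition. Mild acid (pyridinium p-toluenesulfonate, CH2Cl2) then exchanges the amine for the primary hydroxyl and gives 17.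

Step 13. Iodination may be poorly regioselective or go on to polyiodination. Fallback from 21 back to 22 by directed ortho-metalation:
- MOMCl (generated in situ from dimethoxymethane and acetyl chloride) and i-Pr2NEt give triisopropyl[3-methoxy-5-(methoxymethoxy)phenoxy]silane F10;
- n-BuLi in THF at 0 °C lithiates the position between the two directing groups, and I2 gives [4-iodo-3-methoxy-5-(methoxymethoxy)phenoxy]triisopropylsilane F11;
- HCl in MeOH removes the acetal to give 22.

Further compounds

F1 | step 15 | 2-methoxy-6-methyl-4-(triisopropylsilyloxy)benzoic acid | COc1cc(O[Si](C(C)C)(C(C)C)C(C)C)cc(C)c1C(=O)O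
F2 | step 15 | 2-methoxy-6-methyl-4-(triisopropylsilyloxy)benzoyl chloride | COc1cc(O[Si](C(C)C)(C(C)C)C(C)C)cc(C)c1C(=O)Cl
F3 | step 2 | (1R,2S,5S)-2-hydroxy-2-methyl-3-oxo-5-(prop-1-en-2-yl)cyclohexyl benzoate | C=C(C)[C@@H]1CC(=O)[C@@](C)(O)[C@H](OC(=O)c2ccccc2)C1
F4 | step 6 | (1S,2R,4S,5R)-5-(tert-butyldimethylsilyloxy)-2-{[(tert-butyldimethylsilyl)oxy]methyl}-4-hydroxy-4-methyl-3-oxocyclohexyl acetate | CC(=O)O[C@@H]1[C@@H](CO[Si](C)(C)C(C)(C)C)C(=O)[C@@](C)(O)[C@H](O[Si](C)(C)C(C)(C)C)C1
F5 | step 6 | (2S,3R,5S,6R)-3-(tert-butyldimethylsilyloxy)-6-{[(tert-butyldimethylsilyl)oxy]methyl}-2,5-dihydroxy-2-methylcyclohexan-1-one | O[C@@H]1[C@@H](CO[Si](C)(C)C(C)(C)C)C(=O)[C@@](C)(O)[C@H](O[Si](C)(C)C(C)(C)C)C1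
F6 | step 7 | (4S,5R)-5-(tert-butyldimethylsilyloxy)-2-{[(tert-butyldimethylsilyl)oxy]methyl}-4-methyl-4-(triethylsilyloxy)cyclohexane-1,3-dione | O=C1C(CO[Si](C)(C)C(C)(C)C)C(=O)[C@@](C)(O[Si](CC)(CC)CC)[C@H](O[Si](C)(C)C(C)(C)C)C1
F7 | step 7 | (4S,5R)-5-(tert-butyldimethylsilyloxy)-2-{[(tert-butyldimethylsilyl)oxy]methyl}-4-methyl-3-oxo-4-(triethylsilyloxy)cyclohex-1-en-1-yl trifluoromethanesulfonate | FC(F)(F)S(=O)(=O)OC1=C(CO[Si](C)(C)C(C)(C)C)C(=O)[C@@](C)(O[Si](CC)(CC)CC)[C@H](O[Si](C)(C)C(C)(C)C)C1
F8 | step 7 | (5R,6S)-5-(tert-butyldimethylsilyloxy)-2-{[(tert-butyldimethylsilyl)oxy]methyl}-6-methyl-3-[(3E)-pent-3-en-1-yn-1-yl]-6-(triethylsilyloxy)cyclohex-2-en-1-one | C/C=C/C#CC1=C(CO[Si](C)(C)C(C)(C)C)C(=O)[C@@](C)(O[Si](CC)(CC)CC)[C@H](O[Si](C)(C)C(C)(C)C)C1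
F9 | step 10 | (5R,6S)-5-(tert-butyldimethylsilyloxy)-6-hydroxy-2-(hydroxymethyl)-6-methyl-3-[(3E)-2-(piperidin-1-yl)penta-1,3-dien-1-yl]cyclohex-2-en-1-one | C/C=C/C(N1CCCCC1)=CC1=C(CO)C(=O)[C@@](C)(O)[C@H](O[Si](C)(C)C(C)(C)C)C1
F10 | step 13 | triisopropyl[3-methoxy-5-(methoxymethoxy)phenoxy]silane | COCOc1cc(OC)cc(O[Si](C(C)C)(C(C)C)C(C)C)c1
F11 | step 13 | [4-iodo-3-methoxy-5-(methoxymethoxy)phenoxy]triisopropylsilane | COCOc1cc(O[Si](C(C)C)(C(C)C)C(C)C)cc(OC)c1I
A1 | alternative 1 | ethyl (2S,3R)-3-(tert-butyldimethylsilyloxy)-2-methyl-5-oxo-2-(triethylsilyloxy)hexanoate | CC(=O)C[C@@H](O[Si](C)(C)C(C)(C)C)[C@](C)(O[Si](CC)(CC)CC)C(=O)OCC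
A2 | alternative 1 | (5R,6S)-5-(tert-butyldimethylsilyloxy)-6-methyl-6-(triethylsilyloxy)cyclohexane-1,3-dione | O=C1CC(=O)C[C@@H](O[Si](C)(C)C(C)(C)C)[C@]1(C)O[Si](CC)(CC)CC
A3 | alternative 2 | (3S,4R)-4-(tert-butyldimethylsilyloxy)-6-methoxy-3-methyl-2-methylideneoxan-3-ol (either anomer) | C=C1OC(OC)C[C@@H](O[Si](C)(C)C(C)(C)C)[C@]1(C)O
A4 | alternative 2 | (2S,3R)-3-(tert-butyldimethylsilyloxy)-2,5-dihydroxy-2-methylcyclohexanone (5-hydroxyl trans to O3) | O=C1C[C@H](O)C[C@@H](O[Si](C)(C)C(C)(C)C)[C@]1(C)O
A5 | alternative 3 | 4-[(2R)-2-(tert-butyldimethylsilyloxy)-3-oxobutyl]-6-[(E)-prop-1-enyl]-2H-pyran-3-carbaldehyde | C/C=C/C1=CC(C[C@@H](O[Si](C)(C)C(C)(C)C)C(C)=O)=C(C=O)CO1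
A6 | alternative 3 | (6R,7S)-6-(tert-butyldimethylsilyloxy)-7-hydroxy-7-methyl-3-[(E)-prop-1-enyl]-6,7-dihydro-1H-isochromen-8(5H)-one | C/C=C/C1=CC2=C(CO1)C(=O)[C@@](C)(O)[C@H](O[Si](C)(C)C(C)(C)C)C2
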